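## Retrosynthetic overview

1. The C50 polyene is cut at C11=C12 and C11'=C12' (two Wittig reactions) into the C10 dialdehyde 31 and two C20 end-group phosphonium salts: ring A salt 24 (2-prenyl, 2,6-cis) and ring B salt 30 (2,6-trans, hydroxyprenyl carried as its methyl ester).
2. Each salt goes back to a 2-(2-pivaloyloxyethyl)-α-ionone (14 cis, 16 trans): the ketone becomes the vinyl carbinol and then the salt; the arm CH2CH2OPiv becomes CH2CHO and is extended by a Wittig reaction.
3. Both cyclohexene rings come from one ring closure: step 8 forms C1–C6 of the acyclic trienone 13 by acid-induced cation–olefin cyclization and gives the cis ketone 14 (ring A). Part of 14 is then inverted at C6 by base to the trans ketone 16 (ring B, step 9). No other ring is made.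
4. Feature used: C2 of ring A (and C2' of ring B), the CH between the CMe2 carbon C1 and the two-carbon arm C1''–C2'', is C4 of (R)-limonene, whose isopropenyl carbon becomes C1. Opening limonene at its ring alkene gives the chain C3–C4–C5(Me) and the arm in one operation.
5. The trienone comes from the limonene-derived keto pivalate 6 by ethynylation, Saucy–Marbet rearrangement and base isomerization.

Key step: step 8

Remark on the chemistry: positions are numbered as in carotenoids (C1 = CMe2, C2 = CH carrying the C5 side chain through C1''–C2'', C3 = CH2, C4=C5(Me), C6 = CH carrying the polyene through C7; primes for ring B). Acyclic precursors are discussed with the numbers their carbons have after ring closure. The isomerization of step 7 forms both C5=C6 geometric isomers; it is assumed that the 5E isomer 13 can be separated from its 5Z isomer on AgNO3-impregnated silica gel.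

## Route

Step 1
Reactants: 1 (R)-(+)-limonene
Product: 2 (4R)-limonene 1,2-oxide (mixture of epoxide diastereomers)
Conditions: mCPBA (1.0 equiv), CH2Cl2, 0 °C
Reagents that add atoms: mCPBA (3-chloroperoxybenzoic acid), OOC(=O)c1cccc(Cl)c1
Why: Prilezhaev epoxidation is faster at the electron-rich trisubstituted ring alkene than at the isopropenyl group, and the epoxide configuration is irrelevant because both epoxide carbons become carbonyl carbons in step 2.

Step 2
Reactants: 2 (4R)-limonene 1,2-oxide
Product: 4 (3R)-6-oxo-3-(prop-1-en-2-yl)heptanal, via limonene-1,2-diol 3 (not isolated)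
Conditions: H5IO6, THF/H2O, 0 °C → rt
Reagents that add atoms: water, O
Why: Periodic acid hydrolyses the epoxide to the trans-diol and cleaves it at once (Malaprade glycol cleavage), which opens the ring into methyl ketone and aldehyde; the stereocenter, now β to the aldehyde, cannot epimerize.

Step 3
Reactants: 4 (3R)-6-oxo-3-(prop-1-en-2-yl)heptanal
Product: 5 (5R)-7-hydroxy-5-(prop-1-en-2-yl)heptan-2-one
Conditions: NaBH4 (0.3 equiv), EtOH/CH2Cl2, −78 °C
Reagents that add atoms: none
Why: At −78 °C NaBH4 reduces an aldehyde much faster than a methyl ketone (chemoselective hydride reduction), so only the two-carbon arm should be reduced.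

Step 4
Reactants: 5 (5R)-7-hydroxy-5-(prop-1-en-2-yl)heptan-2-one
Product: 6 (3R)-6-oxo-3-(prop-1-en-2-yl)heptyl pivalate
Conditions: PivCl, pyridine, DMAP (cat.), CH2Cl2, 0 °C → rt
Reagents that add atoms: pivaloyl chloride, CC(C)(C)C(Cl)=O
Why: Standard DMAP-catalysed acylation; the pivalate resists the acetylide, alkoxide and H3PO4 of the following steps, and an ester oxygen is too poor a nucleophile to capture the C1 cation of step 8.

Step 5
Reactants: 6 (3R)-6-oxo-3-(prop-1-en-2-yl)heptyl pivalate; 7 ethynylmagnesium bromide
Product: 8 (3R)-6-hydroxy-6-methyl-3-(prop-1-en-2-yl)oct-7-yn-1-yl pivalate (both carbinol epimers)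
Conditions: ethynylmagnesium bromide (1.3 equiv), THF, −20 → 0 °C; then H2O
Reagents that add atoms: ethynylmagnesium bromide (7), C#C[Mg]Br
Why: 1,2-Addition of the alkynyl Grignard reagent to the methyl ketone is fast at 0 °C while the hindered pivalate is left alone; the new carbinol center forms unselectively and disappears in step 6.

Step 6
Reactants: 8 (3R)-6-hydroxy-6-methyl-3-(prop-1-en-2-yl)oct-7-yn-1-yl pivalate; 9 2-methoxypropene
Product: 12 (3R)-6-methyl-10-oxo-3-(prop-1-en-2-yl)undeca-6,7-dien-1-yl pivalate (β-allenyl ketone), via mixed methyl ketal 10 (not isolated), via propargyl isopropenyl ether 11 (not isolated)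
Conditions: 2-methoxypropene (4 equiv), p-TsOH (cat.), toluene, 100 °C, sealed tube; then Et3N
Reagents that add atoms: 2-methoxypropene (9), COC(C)=C
Why: Saucy–Marbet reaction: acid-catalysed ketal exchange and loss of methanol give the propargyl isopropenyl ether, whose [3,3]-sigmatropic (propargyl Claisen) shift gives the β-allenyl ketone; the excess enol ether should consume the trace of acid before it reaches the isopropenyl group.

Step 7
Reactants: 12 β-allenyl ketone
Product: 13 (3R,6E,8E)-6-methyl-10-oxo-3-(prop-1-en-2-yl)undeca-6,8-dien-1-yl pivalate (the 5E trienone)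
Conditions: NaOMe (0.1 equiv), MeOH, 0 °C; chromatography on AgNO3-impregnated silica gel
Reagents that add atoms: none
Why: Methoxide moves the allene into conjugation by enolization and protonation at the central allene carbon (the prototropic isomerization of the pseudoionone synthesis), which should give the 7E dienone as a pair of C5=C6 isomers; the 5E isomer 13 is isolated, and the 5Z isomer that forms beside it is removed by the chromatography and can be returned to the E/Z mixture with a trace of iodine in daylight.

Step 8
Reactants: 13 (5E)-trienone pivalate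
Product: 14 (2R,6R)-2-[2-(pivaloyloxy)ethyl]-α-ionone (2,6-cis), i.e. 2-{(1R,5R)-4,6,6-trimethyl-5-[(1E)-3-oxobut-1-en-1-yl]cyclohex-3-en-1-yl}ethyl pivalate
Conditions: 85% H3PO4, toluene, 0 → 20 °C, vigorous stirring; then ice/aq. NaHCO3
Reagents that add atoms: none
Why: Markovnikov protonation of the 1,1-disubstituted alkene gives the tertiary cation at C1, C6 of the C5=C6 alkene attacks it to form the C1–C6 bond, and the tertiary C5 cation that results loses H4 to leave the C4=C5 alkene. The closest known reactions are the H3PO4 cyclizations of pseudoionone to α-ionone and of pseudoirones to α-irones. Ring A closes in a 6-endo-trig mode (both carbons of the attacking alkene end up in the ring) through a chair. The new stereocenter C6 is controlled by the limonene-derived C2: the C2 arm takes the equatorial place, anti to the forming bond and staggered between the two C1 methyl groups, and the E geometry of C5=C6 puts C7 equatorial as well, so the 2,6-cis ketone should be the main product, and the minor 2,6-trans epimer is separated and kept for the ring B series. The step needs ring closure to be faster than a 1,2-hydride shift or proton loss at C2, which the pre-folded 1,5-diene secures by taking part in the protonation, and it needs proton loss from C4 and not from C6, which H3PO4 at or below room temperature favours kinetically. Only one alkene is basic enough to be protonated, because the arm is held as the pivalate and the dienone is deactivated by its carbonyl group, so neither a second cyclization nor capture of the cation by oxygen should compete.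

Step 9
Reactants: 14 cis ketone pivalate
Product: 16 (2R,6S)-2-[2-(pivaloyloxy)ethyl]-α-ionone (2,6-trans; 2-{(1R,5S)-4,6,6-trimethyl-5-[(1E)-3-oxobut-1-en-1-yl]cyclohex-3-en-1-yl}ethyl pivalate), via potassium trienolate 15 (not isolated)
Conditions: KOt-Bu (0.2 equiv), t-BuOH/THF, 0 °C → rt, Ar; AcOH quench near equilibrium; chromatography, recovered 14 recycled
Reagents that add atoms: none
Why: Catalytic t-butoxide removes the doubly allylic, vinylogous α-hydrogen at C6 to give the extended enolate, and reprotonation at C6 under equilibrating conditions (base-mediated epimerization, as in the conversion of cis-α-irone into trans-α-irone) should favour the 2,6-trans epimer, in which the C6 side chain stands pseudo-axial and so avoids the C5 methyl group and one of the C1 methyl groups; C2 is not acidic and keeps its configuration, and the hindered pivalate is not exchanged by t-butoxide.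

Step 10
Reactants: 14 cis ketone pivalate; 17 vinylmagnesium bromide
Product: 18 2-{(1R,5R)-5-[(1E)-3-hydroxy-3-methylpenta-1,4-dien-1-yl]-4,6,6-trimethylcyclohex-3-en-1-yl}ethyl pivalate (both carbinol epimers)
Conditions: vinylmagnesium bromide (1.5 equiv), THF, −78 → −20 °C; then H2O
Reagents that add atoms: vinylmagnesium bromide (17), C=C[Mg]Br
Why: Vinyl Grignard reagents add 1,2 to ionone-type enones because C7 is shielded by the ring, and at low temperature the pivalate is not attacked; the carbinol configuration is irrelevant because C9 becomes trigonal in step 14.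

Step 11
Reactants: 18 ring A vinyl carbinol pivalate
Product: 19 (1E)-1-[(1R,5R)-5-(2-hydroxyethyl)-2,6,6-trimethylcyclohex-2-en-1-yl]-3-methylpenta-1,4-dien-3-ol
Conditions: i-Bu2AlH (3.5 equiv), CH2Cl2, −78 °C; then aq. NaOH
Reagents that add atoms: none
Why: i-Bu2AlH cleaves the pivalate reductively without acid, so the acid-sensitive tertiary allylic alcohol and both alkenes should survive.

Step 12
Reactants: 19 ring A diol
Product: 20 2-{(1R,5R)-5-[(1E)-3-hydroxy-3-methylpenta-1,4-dien-1-yl]-4,6,6-trimethylcyclohex-3-en-1-yl}acetaldehyde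
Conditions: Dess–Martin periodinane, NaHCO3, CH2Cl2, 0 °C
Reagents that add atoms: none
Why: Dess–Martin oxidation stops at the aldehyde and cannot oxidize the tertiary alcohol, and the NaHCO3 buffer keeps acetic acid from ionizing the allylic carbinol.

Step 13
Reactants: 20 ring A hydroxy aldehyde; 21 isopropyltriphenylphosphonium iodide
Product: 23 (1E)-3-methyl-1-[(1R,5S)-2,6,6-trimethyl-5-(3-methylbut-2-en-1-yl)cyclohex-2-en-1-yl]penta-1,4-dien-3-ol, via isopropylidenetriphenylphosphorane 22 (not isolated)
Conditions: 21 (2.5 equiv), n-BuLi, THF, 0 °C; then 20, −78 °C → rt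
Reagents that add atoms: isopropyltriphenylphosphonium iodide (21), CC(C)[P+](c1ccccc1)(c1ccccc1)c1ccccc1.[I-]
Why: Wittig olefination of the aldehyde with the non-stabilized isopropylidene ylide gives the prenyl group (no alkene geometry arises); the excess ylide covers deprotonation of the tertiary alcohol.

Step 14
Reactants: 23 ring A prenyl vinyl carbinol
Product: 24 {(2E,4E)-3-methyl-5-[(1R,5S)-2,6,6-trimethyl-5-(3-methylbut-2-en-1-yl)cyclohex-2-en-1-yl]penta-2,4-dien-1-yl}triphenylphosphonium bromide (ring A salt)
Conditions: PPh3·HBr, MeOH, 0 °C → rt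
Reagents that add atoms: triphenylphosphine hydrobromide, [Br-].c1ccc(cc1)[PH+](c1ccccc1)c1ccccc1
Why: The acid ionizes the tertiary bis-allylic carbinol to a pentadienyl cation that PPh3 captures at the unhindered terminal carbon C11 (the SN1' route to C15 Wittig salts), which should give mainly the 9E salt, while the isolated ring and prenyl alkenes are not protonated by this weak acid.

Step 15
Reactants: 16 trans ketone pivalate; 17 vinylmagnesium bromide
Product: 25 2-{(1R,5S)-5-[(1E)-3-hydroxy-3-methylpenta-1,4-dien-1-yl]-4,6,6-trimethylcyclohex-3-en-1-yl}ethyl pivalate (both carbinol epimers)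
Conditions: vinylmagnesium bromide (1.5 equiv), THF, −78 → −20 °C; then H2O
Reagents that add atoms: vinylmagnesium bromide (17), C=C[Mg]Br
Why: Grignard 1,2-addition to the enone as in step 10, with the pivalate untouched at low temperature.

Step 16
Reactants: 25 ring B vinyl carbinol pivalate
Product: 26 (1E)-1-[(1S,5R)-5-(2-hydroxyethyl)-2,6,6-trimethylcyclohex-2-en-1-yl]-3-methylpenta-1,4-dien-3-ol
Conditions: i-Bu2AlH (3.5 equiv), CH2Cl2, −78 °C; then aq. NaOH
Reagents that add atoms: none
Why: Reductive, non-acidic cleavage of the pivalate as in step 11.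

Step 17
Reactants: 26 ring B diol
Product: 27 2-{(1R,5S)-5-[(1E)-3-hydroxy-3-methylpenta-1,4-dien-1-yl]-4,6,6-trimethylcyclohex-3-en-1-yl}acetaldehyde
Conditions: Dess–Martin periodinane, NaHCO3, CH2Cl2, 0 °C
Reagents that add atoms: none
Why: Buffered Dess–Martin oxidation of the primary alcohol only, as in step 12.

Step 18
Reactants: 27 ring B hydroxy aldehyde; 28 methyl 2-(triphenylphosphoranylidene)propanoate
Product: 29 methyl (2E)-4-{(1R,5S)-5-[(1E)-3-hydroxy-3-methylpenta-1,4-dien-1-yl]-4,6,6-trimethylcyclohex-3-en-1-yl}-2-methylbut-2-enoate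
Conditions: 28 (1.3 equiv), CH2Cl2, rt
Reagents that add atoms: methyl 2-(triphenylphosphoranylidene)propanoate (28), COC(=O)C(C)=P(c1ccccc1)(c1ccccc1)c1ccccc1
Why: The stabilized ylide reacts only with the aldehyde, and the Wittig reaction of such ylides is E-selective, so it should give the (E)-2-methylbut-2-enoate with the geometry of the hydroxyprenyl group.

Step 19
Reactants: 29 ring B enoate vinyl carbinol
Product: 30 {(2E,4E)-5-[(1S,5R)-5-[(2E)-4-methoxy-3-methyl-4-oxobut-2-en-1-yl]-2,6,6-trimethylcyclohex-2-en-1-yl]-3-methylpenta-2,4-dien-1-yl}triphenylphosphonium bromide (ring B salt)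
Conditions: PPh3·HBr, MeOH, 0 °C → rt
Reagents that add atoms: triphenylphosphine hydrobromide, [Br-].c1ccc(cc1)[PH+](c1ccccc1)c1ccccc1
Why: SN1' phosphonium salt formation as in step 14; the methyl enoate is inert to the weak acid and cannot transesterify in methanol.

Step 20
Reactants: 24 ring A salt; 31 (2E,4E,6E)-2,7-dimethylocta-2,4,6-trienedial (C10 dialdehyde)
Product: 33 (2S,6R)-2-(3-methylbut-2-en-1-yl)-12'-apo-ε-caroten-12'-al (all-E C30 aldehyde), via ring A ylide 32 (not isolated)
Conditions: NaOMe, MeOH/CH2Cl2, 0 °C → rt, 31 (3 equiv), Ar, dim light; then I2 (cat.), hexane, rt, daylight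
Reagents that add atoms: C10 dialdehyde (31), O=C/C(C)=C/C=C/C=C(C)/C=O
Why: NaOMe turns 24 into the allylic ylide, which condenses with one aldehyde group of the dialdehyde used in excess (Wittig reaction); the new C11=C12 bond forms as an E/Z mixture that iodine equilibrates to E.

Step 21
Reactants: 30 ring B salt; 33 C30 aldehyde
Product: 35 methyl (2E)-4-[(2S,6R,2'R,6'S)-2-(3-methylbut-2-en-1-yl)-ε,ε-caroten-2'-yl]-2-methylbut-2-enoate (all-E C51 ester), via ring B ylide 34 (not isolated)
Conditions: NaOMe, MeOH/CH2Cl2, 0 °C → rt, Ar, dim light; then heptane, reflux, dark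
Reagents that add atoms: none
Why: Second Wittig reaction, forming C11'=C12'; the ester and the stereocenters are inert to the semi-stabilized ylide, and heating converts 11'Z material into the all-E polyene.

Step 22
Reactants: 35 C51 methyl ester
Product: 36 CNP0304855.1, (2S,6R,2'R,6'S)-2'-[(2E)-4-hydroxy-3-methylbut-2-en-1-yl]-2-(3-methylbut-2-en-1-yl)-ε,ε-carotene
Conditions: i-Bu2AlH (2.5 equiv), CH2Cl2/toluene, −78 °C, Ar, dim light; then aq. NaOH
Reagents that add atoms: none
Why: i-Bu2AlH at −78 °C reduces the conjugated methyl ester to the primary allylic alcohol by 1,2-hydride delivery with retention of the E geometry, and the polyene and the four stereocenters are not touched.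

## Compound list

1 | (R)-(+)-limonene | CC1=CC[C@@H](CC1)C(C)=C | starting material
2 | (4R)-limonene 1,2-oxide, epoxide diastereomers | CC12OC1C[C@@H](CC2)C(C)=C | intermediate
3 | (4R)-1-methyl-4-(prop-1-en-2-yl)cyclohexane-1,2-diol (limonene-1,2-diol) | CC1(O)CC[C@H](CC1O)C(C)=C | intermediate (not isolated)
4 | (3R)-6-oxo-3-(prop-1-en-2-yl)heptanal | O=CC[C@@H](CCC(C)=O)C(C)=C | intermediate
5 | (5R)-7-hydroxy-5-(prop-1-en-2-yl)heptan-2-one | CC(=O)CC[C@H](CCO)C(C)=C | intermediate
6 | (3R)-6-oxo-3-(prop-1-en-2-yl)heptyl pivalate | CC(=O)CC[C@H](CCOC(=O)C(C)(C)C)C(C)=C | intermediate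
7 | ethynylmagnesium bromide | C#C[Mg]Br | starting material
8 | (3R)-6-hydroxy-6-methyl-3-(prop-1-en-2-yl)oct-7-yn-1-yl pivalate, carbinol epimers | C#CC(C)(O)CC[C@H](CCOC(=O)C(C)(C)C)C(C)=C | intermediate
9 | 2-methoxypropene | COC(C)=C | starting material
10 | (3R)-6-[(2-methoxypropan-2-yl)oxy]-6-methyl-3-(prop-1-en-2-yl)oct-7-yn-1-yl pivalate (mixed methyl ketal) | C#CC(C)(OC(C)(C)OC)CC[C@H](CCOC(=O)C(C)(C)C)C(C)=C | intermediate (not isolated)
11 | (3R)-6-methyl-3-(prop-1-en-2-yl)-6-(prop-1-en-2-yloxy)oct-7-yn-1-yl pivalate (propargyl isopropenyl ether) | C#CC(C)(OC(C)=C)CC[C@H](CCOC(=O)C(C)(C)C)C(C)=C | intermediate (not isolated)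
12 | (3R)-6-methyl-10-oxo-3-(prop-1-en-2-yl)undeca-6,7-dien-1-yl pivalate (β-allenyl ketone) | CC(=O)CC=C=C(C)CC[C@H](CCOC(=O)C(C)(C)C)C(C)=C | intermediate
13 | (3R,6E,8E)-6-methyl-10-oxo-3-(prop-1-en-2-yl)undeca-6,8-dien-1-yl pivalate (5E trienone, key precursor) | CC(C)(C)C(=O)OCC[C@H](C(C)=C)CC/C(C)=C/C=C/C(C)=O | intermediate
14 | (2R,6R)-2-[2-(pivaloyloxy)ethyl]-α-ionone, 2,6-cis (key product) | CC(C)(C)C(=O)OCC[C@H]1CC=C(C)[C@@H](/C=C/C(C)=O)C1(C)C | intermediate
15 | potassium trienolate of 14 (deprotonated at C6) | CC(C)(C)C(=O)OCC[C@H]1CC=C(C)C(=CC=C(C)[O-])C1(C)C.[K+] | intermediate (not isolated)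
16 | (2R,6S)-2-[2-(pivaloyloxy)ethyl]-α-ionone, 2,6-trans | CC(C)(C)C(=O)OCC[C@H]1CC=C(C)[C@H](/C=C/C(C)=O)C1(C)C | intermediate
17 | vinylmagnesium bromide | C=C[Mg]Br | starting material
18 | ring A vinyl carbinol pivalate (cis, carbinol epimers) | CC(C)(C)C(=O)OCC[C@H]1CC=C(C)[C@@H](/C=C/C(C)(O)C=C)C1(C)C | intermediate
19 | ring A diol (cis) | OCC[C@H]1CC=C(C)[C@@H](/C=C/C(C)(O)C=C)C1(C)C | intermediate
20 | ring A hydroxy aldehyde (cis) | O=CC[C@H]1CC=C(C)[C@@H](/C=C/C(C)(O)C=C)C1(C)C | intermediate
21 | isopropyltriphenylphosphonium iodide | CC(C)[P+](c1ccccc1)(c1ccccc1)c1ccccc1.[I-] | starting material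
22 | isopropylidenetriphenylphosphorane | CC(C)=P(c1ccccc1)(c1ccccc1)c1ccccc1 | intermediate (not isolated)
23 | ring A prenyl vinyl carbinol (cis) | CC(C)=CC[C@H]1CC=C(C)[C@@H](/C=C/C(C)(O)C=C)C1(C)C | intermediate
24 | ring A C20 phosphonium bromide | CC(C)=CC[C@H]1CC=C(C)[C@@H](/C=C/C(C)=C/C[P+](c2ccccc2)(c2ccccc2)c2ccccc2)C1(C)C.[Br-] | intermediate
25 | ring B vinyl carbinol pivalate (trans, carbinol epimers) | CC(C)(C)C(=O)OCC[C@H]1CC=C(C)[C@H](/C=C/C(C)(O)C=C)C1(C)C | intermediate
26 | ring B diol (trans) | OCC[C@H]1CC=C(C)[C@H](/C=C/C(C)(O)C=C)C1(C)C | intermediate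
27 | ring B hydroxy aldehyde (trans) | O=CC[C@H]1CC=C(C)[C@H](/C=C/C(C)(O)C=C)C1(C)C | intermediate
28 | methyl 2-(triphenylphosphoranylidene)propanoate | COC(=O)C(C)=P(c1ccccc1)(c1ccccc1)c1ccccc1 | starting material
29 | ring B (E)-enoate vinyl carbinol (trans) | COC(=O)/C(C)=C/C[C@H]1CC=C(C)[C@H](/C=C/C(C)(O)C=C)C1(C)C | intermediate
30 | ring B C21 phosphonium bromide (methyl ester) | COC(=O)/C(C)=C/C[C@H]1CC=C(C)[C@H](/C=C/C(C)=C/C[P+](c2ccccc2)(c2ccccc2)c2ccccc2)C1(C)C.[Br-] | intermediate
31 | (2E,4E,6E)-2,7-dimethylocta-2,4,6-trienedial | O=C/C(C)=C/C=C/C=C(C)/C=O | starting material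
32 | ring A ylide | CC(C)=CC[C@H]1CC=C(C)[C@@H](/C=C/C(C)=C/C=P(c2ccccc2)(c2ccccc2)c2ccccc2)C1(C)C | intermediate (not isolated)
33 | (2S,6R)-2-(3-methylbut-2-en-1-yl)-12'-apo-ε-caroten-12'-al, all-E | CC(C)=CC[C@H]1CC=C(C)[C@@H](/C=C/C(C)=C/C=C/C(C)=C/C=C/C=C(C)/C=O)C1(C)C | intermediate
34 | ring B ylide | COC(=O)/C(C)=C/C[C@H]1CC=C(C)[C@H](/C=C/C(C)=C/C=P(c2ccccc2)(c2ccccc2)c2ccccc2)C1(C)C | intermediate (not isolated)
35 | all-E C51 methyl ester (target with CO2Me in place of CH2OH) | CC(C)=CC[C@H]1CC=C(C)[C@@H](/C=C/C(C)=C/C=C/C(C)=C/C=C/C=C(C)/C=C/C=C(C)/C=C/[C@H]2C(C)=CC[C@H](C/C=C(\C)C(=O)OC)C2(C)C)C1(C)C | intermediate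
36 | CNP0304855.1 | CC(C)=CC[C@H]1CC=C(C)[C@@H](/C=C/C(C)=C/C=C/C(C)=C/C=C/C=C(C)/C=C/C=C(C)/C=C/[C@H]2C(C)=CC[C@H](C/C=C(\C)CO)C2(C)C)C1(C)C | target

## Step count and risks

Total step count: 22.
Longest linear sequence: 16 steps (steps 1–8, 10–14, 20–22; the ring B branch, steps 1–9, 15–19, 21–22, is equally long).

The three steps most likely to fail:

**Step 8 (key cyclization).** The C1 cation may suffer a 1,2-hydride shift from C2, or reversible proton loss toward a C1=C2 alkene, before the ring closes; either would erode the configuration at C2. Proton loss from the C5 cation may also go partly toward C6. The fallback sets out from 13 and activates the isopropenyl group with Hg(OTf)2·PhNMe2 in MeNO2 at −20 °C instead of with a proton. The bridged mercurinium ion has no open cation next to C2 and should be opened at C1 by C6 in an anti fashion through the same chair. After aq. NaCl this would give the cyclized alkylmercury chloride F1. Demercuration with Bu3SnH/AIBN in toluene turns CH2HgCl into the second C1 methyl group, and the fallback comes back to the route at 14.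

**Step 9 (epimerization at C6).** The trienolate may be reprotonated at C4 or at C8 instead of at C6, which would move the ring alkene into conjugation with loss of the C6 stereocenter or deconjugate the enone. The equilibrium may also stop with much cis ketone left, and aldol self-condensation of the methyl ketone would drain material. The fallback sets out from 12 and uses kinetic ring closure instead of equilibration. The NaOMe isomerization of 12 gives, beside 13, the (3R,6Z,8E)-trienone pivalate F2 (the 5Z isomer), which is collected from the chromatography on AgNO3-impregnated silica gel. Treated with 85% H3PO4 in toluene at 0 → 20 °C, F2 should close the C1–C6 bond through the same chair with the C2 arm equatorial. The Z geometry at C5=C6 then places C7 axial, which is the 2,6-trans relationship, provided ring closure is faster than E/Z equilibration of the O-protonated dienone. The fallback comes back to the route at 16.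

**Step 6 (Saucy–Marbet rearrangement).** At the hindered tertiary propargylic alcohol the acid catalyst may start a Rupe or Meyer–Schuster rearrangement, or act on the isopropenyl group, faster than ketal exchange and the Claisen shift take place. The fallback sets out from 8 and makes the Meyer–Schuster rearrangement the intended reaction: VO(OSiPh3)3 (cat.) in xylene at 140 °C would give the enal F3 as an E/Z mixture. Crossed aldol condensation of F3 with acetone (aq. NaOH, acetone, rt) should give the 7E trienone as the same pair of C5=C6 isomers, so the fallback comes back to the route at 13 after the same chromatography, and step 7 is not needed.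

## Further compounds

F1 | step 8 | 2-{(1R,5R)-6-(chloromercuriomethyl)-4,6-dimethyl-5-[(1E)-3-oxobut-1-en-1-yl]cyclohex-3-en-1-yl}ethyl pivalate (epimers at C1) | CC(C)(C)C(=O)OCC[C@H]1CC=C(C)[C@@H](/C=C/C(C)=O)C1(C)C[Hg]Cl
F2 | step 9 | (3R,6Z,8E)-6-methyl-10-oxo-3-(prop-1-en-2-yl)undeca-6,8-dien-1-yl pivalate (5Z trienone) | CC(C)(C)C(=O)OCC[C@H](C(C)=C)CC/C(C)=C\C=C\C(C)=O
F3 | step 6 | (3R)-6-methyl-8-oxo-3-(prop-1-en-2-yl)oct-6-en-1-yl pivalate (E/Z enal) | O=CC=C(C)CC[C@H](CCOC(=O)C(C)(C)C)C(C)=C
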